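**Retrosynthetic overview**

- The target is a trimer: non-aromatic ring A (2-butanoyl-3,5-dihydroxy-4,4-dimethylcyclohexadienone; C1 = ring carbonyl, C2 = butanoyl carbon, C4 = CMe2, C6 = CH2-bearing carbon) – CH2 – ring B (butanoylphloroglucinol) – CH2 – ring C (its 4-O-methyl ether). Both bridges are cut at the aryl–CH2 bonds on rings B and C (quinone-methide alkylations), so only ring A has to be built.
- Ring A is disconnected at C1–C2 and C5–C6 into a two-carbon siloxyalkyne TBSOCH2–C≡C–OTIPS (C6 and C1, bringing the bridge carbon) and a four-carbon 4,4-dimethyl-3-siloxycyclobutenone (C5, C4, C3, C2). The butanoyl group is put on C2 afterwards by O-to-C acyl transfer.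
- Enabling feature: C4 of ring A is quaternary (two methyl groups) and lies between the oxygen-bearing C3 and C5. Ring A is therefore a blocked cyclohexadienone that cannot aromatise, which is what 6π closure of a dienylketene onto a CMe2 terminus delivers, and the alternating oxygens at C1, C3 and C5 match the polarity of a ketene/siloxyalkyne union.
- Ring order: four-membered ring (dimethylketene + ethoxyethyne) → ring A by strain-release ring expansion → C2 butanoylation → ring B joined → aminomethyl handle on ring B → ring C joined.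

Key step: step 5

Remark: ring A is an enolised β-triketone and is drawn throughout in the tautomer of the target SMILES. The target and all isolated intermediates are achiral. Ethoxyethyne (solution in hexanes), the propargyl silyl ether, 1-(2,4,6-trihydroxyphenyl)butan-1-one and Eschenmoser's salt are taken as commercial.

**Route**

Step 1
Reactants: 1 2-methylpropanoyl chloride; 2 ethoxyethyne
Product: 4 3-ethoxy-4,4-dimethylcyclobut-2-en-1-one, via dimethylketene 3 (not isolated)
Conditions: Et3N, Et2O, 0 °C to rt
Reagents that add atoms: none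
Why: Dehydrochlorination of 1 gives dimethylketene, which should undergo the classical thermal [2+2] ketene–alkoxyalkyne cycloaddition with 2, the nucleophilic unsubstituted alkyne carbon bonding to the ketene carbonyl carbon so that ethoxy ends up at C3 and the CMe2 carbon at C4.

Step 2
Reactants: 4 3-ethoxy-4,4-dimethylcyclobut-2-en-1-one
Product: 5 3-hydroxy-4,4-dimethylcyclobut-2-en-1-one
Conditions: 1 M aq. HCl, THF, 0 °C to rt
Reagents that add atoms: water, O
Why: Acid-catalysed hydrolysis of a vinylogous ester (conjugate addition of water, loss of ethanol) is the standard conversion of 3-ethoxycyclobutenones into cyclobutane-1,3-diones, and cold dilute acid should avoid retro-Claisen opening of the strained ring.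

Step 3
Reactants: 5 3-hydroxy-4,4-dimethylcyclobut-2-en-1-one
Product: 6 4,4-dimethyl-3-[(triisopropylsilyl)oxy]cyclobut-2-en-1-one
Conditions: i-Pr3SiCl, Et3N, CH2Cl2, 0 °C
Reagents that add atoms: chlorotriisopropylsilane, CC(C)[Si](Cl)(C(C)C)C(C)C
Why: O-silylation of a strongly acidic vinylogous acid should give the vinylogous silyl ester, which is inert to ketenes and removable later with fluoride without any acid.

Step 4
Reactants: 7 tert-butyl(dimethyl)(prop-2-yn-1-yloxy)silane
Product: 10 tert-butyl(dimethyl)({3-[(triisopropylsilyl)oxy]prop-2-yn-1-yl}oxy)silane, via alkynyllithium 8 (not isolated), via lithium ynolate 9 (not isolated)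
Conditions: n-BuLi, THF, −78 °C; then t-BuOOLi (from t-BuOOH and LiN(SiMe3)2), −78 to 0 °C; then i-Pr3SiOTf, −78 °C
Reagents that add atoms: tert-butyl hydroperoxide, CC(C)(C)OO; triisopropylsilyl trifluoromethanesulfonate, CC(C)[Si](OS(=O)(=O)C(F)(F)F)(C(C)C)C(C)C
Why: Oxidation of a lithium acetylide by oxygen transfer from t-BuOOLi to the ynolate, followed by O-silylation with a bulky silyl triflate, is the established acetylide-oxidation route to 1-siloxyalkynes, and the propargylic silyl ether should tolerate it at low temperature.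

Step 5
Reactants: 6 4,4-dimethyl-3-[(triisopropylsilyl)oxy]cyclobut-2-en-1-one; 10 tert-butyl(dimethyl)({3-[(triisopropylsilyl)oxy]prop-2-yn-1-yl}oxy)silane
Product: 14 2-({[tert-butyl(dimethyl)silyl]oxy}methyl)-6,6-dimethyl-3,5-bis[(triisopropylsilyl)oxy]cyclohexa-2,4-dien-1-one, via vinylketene 11 (not isolated), via alkenylcyclobutenone 12 (not isolated), via dienylketene 13 (not isolated)
Conditions: toluene (degassed), 120 °C, sealed tube
Reagents that add atoms: none
Why: Proposed new method: heat should open the strained four-membered ring of 6 by 4π-electrocyclic ring opening (strain release) to vinylketene 11, whose ketene C=C should add the electron-rich siloxyalkyne 10 in a regioselective [2+2] cycloaddition to 12, forming both new ring bonds at once: the nucleophilic alkyne carbon bearing CH2OTBS bonds to the ketene carbonyl carbon and the oxygen-bearing alkyne carbon to the ketene α-carbon. Alkenylcyclobutenone 12 should then open by a second 4π-electrocyclic ring opening to dienylketene 13, and ring A closes by thermal disrotatory 6π-electrocyclisation of the ketene carbon onto the CMe2 terminus; because that terminus is fully substituted, the product cannot tautomerise to a phenol and stays as dienone 14. The closest known reaction type is the Danheiser benzannulation of cyclobutenones with alkoxy- and siloxyalkynes, which gives resorcinol ethers by the same four pericyclic steps, together with the well-known closure of dienylketenes to 6,6-disubstituted cyclohexa-2,4-dienones; what is new is a 4,4-dimethyl-3-siloxycyclobutenone that makes the cascade end at the blocked dienone. No stereocentre remains in 14, since the one of racemic 12 is destroyed on ring opening. The step needs regioselectivity in the [2+2], secured by the polarisation of the siloxyalkyne against the electrophilic ketene carbon, and it needs the dienylketene isomer with ketene and alkenyl group cis, which should be drained from the reversible ring-opening equilibria by the irreversible 6π closure; both kinds of silyl ether are inert to ketenes.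

Step 6
Reactants: 14 2-({[tert-butyl(dimethyl)silyl]oxy}methyl)-6,6-dimethyl-3,5-bis[(triisopropylsilyl)oxy]cyclohexa-2,4-dien-1-one
Product: 15 2-({[tert-butyl(dimethyl)silyl]oxy}methyl)-3,5-dihydroxy-6,6-dimethylcyclohexa-2,4-dien-1-one
Conditions: Bu4NF (2 equiv), AcOH (2 equiv), THF, −40 to −20 °C; pH 5 buffer work-up; used at once
Reagents that add atoms: none
Why: Fluoride should cleave the two silyl enol ethers (vinylogous silyl esters with a stabilised enolate as leaving group on silicon) far faster than the primary alkyl silyl ether, and the acetic acid buffer should keep the liberated trione from losing its silyloxymethyl group.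

Step 7
Reactants: 15 2-({[tert-butyl(dimethyl)silyl]oxy}methyl)-3,5-dihydroxy-6,6-dimethylcyclohexa-2,4-dien-1-one; 16 butanoic acid
Product: 18 2-butanoyl-6-({[tert-butyl(dimethyl)silyl]oxy}methyl)-3,5-dihydroxy-4,4-dimethylcyclohexa-2,5-dien-1-one, via enol butanoate 17 (not isolated)
Conditions: N,N'-dicyclohexylcarbodiimide, 4-(dimethylamino)pyridine (1.2 equiv), CH2Cl2, 0 °C to rt
Reagents that add atoms: none
Why: Carbodiimide activation should give an enol ester (drawn as the 3-O-ester 17; any enol ester converges), which rearranges by 4-(dimethylamino)pyridine-mediated O-to-C acyl transfer to the only free enolic carbon of 15, the established one-pot C-acylation of cyclic 1,3-diones.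

Step 8
Reactants: 18 2-butanoyl-6-({[tert-butyl(dimethyl)silyl]oxy}methyl)-3,5-dihydroxy-4,4-dimethylcyclohexa-2,5-dien-1-one; 19 1-(2,4,6-trihydroxyphenyl)butan-1-one (5 equiv, excess recovered)
Product: 22 2-butanoyl-6-[(3-butanoyl-2,4,6-trihydroxyphenyl)methyl]-3,5-dihydroxy-4,4-dimethylcyclohexa-2,5-dien-1-one, via hydroxymethyl trione 20 (not isolated), via methylidene trione 21 (not isolated)
Conditions: TsOH·H2O (cat.), 1,4-dioxane–H2O, 50 °C
Reagents that add atoms: none
Why: Acid should cleave the silyl ether to 20, which dehydrates as 2-hydroxymethyl-1,3-diones do to the quinone-methide-like Michael acceptor 21, and this alkylates the phloroglucinol ring of 19 at carbon (Friedel–Crafts/Michael alkylation, the reactive path of formaldehyde-type methylene bridging); 18 has no free nucleophilic carbon and cannot self-condense, and the excess of symmetric 19 should suppress double alkylation.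

Step 9
Reactants: 22 2-butanoyl-6-[(3-butanoyl-2,4,6-trihydroxyphenyl)methyl]-3,5-dihydroxy-4,4-dimethylcyclohexa-2,5-dien-1-one; 23 N,N-dimethylmethaniminium iodide (Eschenmoser's salt)
Product: 24 2-butanoyl-6-({3-butanoyl-5-[(dimethylamino)methyl]-2,4,6-trihydroxyphenyl}methyl)-3,5-dihydroxy-4,4-dimethylcyclohexa-2,5-dien-1-one
Conditions: i-Pr2NEt, MeCN, 0 °C to rt
Reagents that add atoms: none
Why: Mannich aminomethylation with a preformed iminium salt should occur at the single remaining nucleophilic C–H of 22 (ring B, between two hydroxyls), since ring A is fully substituted.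

Step 10
Reactants: 19 1-(2,4,6-trihydroxyphenyl)butan-1-one
Product: 25 1-(2,6-dihydroxy-4-methoxyphenyl)butan-1-one
Conditions: Me2SO4 (1 equiv), K2CO3 (1 equiv), acetone, rt
Reagents that add atoms: dimethyl sulfate, COS(=O)(=O)OC
Why: Williamson O-methylation should be selective for the 4-hydroxyl, the only one not held in a hydrogen bond to the ketone and the most acidic.

Step 11
Reactants: 24 2-butanoyl-6-({3-butanoyl-5-[(dimethylamino)methyl]-2,4,6-trihydroxyphenyl}methyl)-3,5-dihydroxy-4,4-dimethylcyclohexa-2,5-dien-1-one; 25 1-(2,6-dihydroxy-4-methoxyphenyl)butan-1-one (4 equiv, excess recovered)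
Product: 27 2-butanoyl-6-({3-butanoyl-5-[(3-butanoyl-2,4-dihydroxy-6-methoxyphenyl)methyl]-2,4,6-trihydroxyphenyl}methyl)-3,5-dihydroxy-4,4-dimethylcyclohexa-2,5-dien-1-one, via ring B quinone methide 26 (not isolated)
Conditions: 1,4-dioxane, 90 °C
Reagents that add atoms: none
Why: Thermal loss of dimethylamine from the phenolic Mannich base should give quinone methide 26, which is trapped at carbon by the electron-rich ring of 25 (Michael-type C-alkylation, the standard use of phenolic Mannich bases); 24 has no free nucleophilic carbon and the excess of symmetric 25 should favour monoalkylation at either of its two equivalent positions.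

**Compound list**

1 | 2-methylpropanoyl chloride | CC(C)C(Cl)=O | starting material
2 | ethoxyethyne | CCOC#C | starting material
3 | dimethylketene (2-methylprop-1-en-1-one) | CC(C)=C=O | intermediate
4 | 3-ethoxy-4,4-dimethylcyclobut-2-en-1-one | CCOC1=CC(=O)C1(C)C | intermediate
5 | 3-hydroxy-4,4-dimethylcyclobut-2-en-1-one (enol of 2,2-dimethylcyclobutane-1,3-dione) | OC1=CC(=O)C1(C)C | intermediate
6 | 4,4-dimethyl-3-[(triisopropylsilyl)oxy]cyclobut-2-en-1-one | CC(C)[Si](OC1=CC(=O)C1(C)C)(C(C)C)C(C)C | intermediate
7 | tert-butyl(dimethyl)(prop-2-yn-1-yloxy)silane | C#CCO[Si](C)(C)C(C)(C)C | starting material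
8 | alkynyllithium LiC≡CCH2OTBS | [Li]C#CCO[Si](C)(C)C(C)(C)C | intermediate
9 | lithium ynolate LiOC≡CCH2OTBS | [Li]OC#CCO[Si](C)(C)C(C)(C)C | intermediate
10 | tert-butyl(dimethyl)({3-[(triisopropylsilyl)oxy]prop-2-yn-1-yl}oxy)silane | CC(C)[Si](OC#CCO[Si](C)(C)C(C)(C)C)(C(C)C)C(C)C | intermediate
11 | 4-methyl-3-[(triisopropylsilyl)oxy]penta-1,3-dien-1-one (vinylketene) | O=C=CC(O[Si](C(C)C)(C(C)C)C(C)C)=C(C)C | intermediate
12 | racemic 2-({[tert-butyl(dimethyl)silyl]oxy}methyl)-4-{2-methyl-1-[(triisopropylsilyl)oxy]prop-1-en-1-yl}-3-[(triisopropylsilyl)oxy]cyclobut-2-en-1-one | O=C1C(CO[Si](C)(C)C(C)(C)C)=C(O[Si](C(C)C)(C(C)C)C(C)C)C1C(O[Si](C(C)C)(C(C)C)C(C)C)=C(C)C | intermediate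
13 | (3E)-2-({[tert-butyl(dimethyl)silyl]oxy}methyl)-6-methyl-3,5-bis[(triisopropylsilyl)oxy]hepta-1,3,5-trien-1-one (dienylketene; ketene carbon and dimethylvinyl group cis on the central C=C) | O=C=C(CO[Si](C)(C)C(C)(C)C)/C(O[Si](C(C)C)(C(C)C)C(C)C)=C\C(O[Si](C(C)C)(C(C)C)C(C)C)=C(C)C | intermediate
14 | 2-({[tert-butyl(dimethyl)silyl]oxy}methyl)-6,6-dimethyl-3,5-bis[(triisopropylsilyl)oxy]cyclohexa-2,4-dien-1-one | O=C1C(CO[Si](C)(C)C(C)(C)C)=C(O[Si](C(C)C)(C(C)C)C(C)C)C=C(O[Si](C(C)C)(C(C)C)C(C)C)C1(C)C | intermediate
15 | 2-({[tert-butyl(dimethyl)silyl]oxy}methyl)-3,5-dihydroxy-6,6-dimethylcyclohexa-2,4-dien-1-one | O=C1C(CO[Si](C)(C)C(C)(C)C)=C(O)C=C(O)C1(C)C | intermediate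
16 | butanoic acid | CCCC(O)=O | starting material
17 | 2-({[tert-butyl(dimethyl)silyl]oxy}methyl)-5-hydroxy-4,4-dimethyl-3-oxocyclohexa-1,5-dien-1-yl butanoate | O=C1C(CO[Si](C)(C)C(C)(C)C)=C(OC(=O)CCC)C=C(O)C1(C)C | intermediate
18 | 2-butanoyl-6-({[tert-butyl(dimethyl)silyl]oxy}methyl)-3,5-dihydroxy-4,4-dimethylcyclohexa-2,5-dien-1-one | CCCC(=O)C1=C(O)C(C)(C)C(O)=C(CO[Si](C)(C)C(C)(C)C)C1=O | intermediate
19 | 1-(2,4,6-trihydroxyphenyl)butan-1-one | CCCC(=O)c1c(O)cc(O)cc1O | starting material
20 | 2-butanoyl-3,5-dihydroxy-6-(hydroxymethyl)-4,4-dimethylcyclohexa-2,5-dien-1-one | CCCC(=O)C1=C(O)C(C)(C)C(O)=C(CO)C1=O | intermediate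
21 | 2-butanoyl-3-hydroxy-4,4-dimethyl-6-methylidenecyclohex-2-ene-1,5-dione | CCCC(=O)C1=C(O)C(C)(C)C(=O)C(=C)C1=O | intermediate
22 | 2-butanoyl-6-[(3-butanoyl-2,4,6-trihydroxyphenyl)methyl]-3,5-dihydroxy-4,4-dimethylcyclohexa-2,5-dien-1-one | CCCC(=O)C1=C(O)C(C)(C)C(O)=C(Cc2c(O)cc(O)c(C(=O)CCC)c2O)C1=O | intermediate
23 | N,N-dimethylmethaniminium iodide (Eschenmoser's salt) | C=[N+](C)C.[I-] | starting material
24 | 2-butanoyl-6-({3-butanoyl-5-[(dimethylamino)methyl]-2,4,6-trihydroxyphenyl}methyl)-3,5-dihydroxy-4,4-dimethylcyclohexa-2,5-dien-1-one | CCCC(=O)C1=C(O)C(C)(C)C(O)=C(Cc2c(O)c(CN(C)C)c(O)c(C(=O)CCC)c2O)C1=O | intermediate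
25 | 1-(2,6-dihydroxy-4-methoxyphenyl)butan-1-one | CCCC(=O)c1c(O)cc(OC)cc1O | intermediate
26 | 2-butanoyl-4-[(5-butanoyl-2,4-dihydroxy-3,3-dimethyl-6-oxocyclohexa-1,4-dien-1-yl)methyl]-3,5-dihydroxy-6-methylidenecyclohexa-2,4-dien-1-one (ring B quinone methide) | C=C1C(O)=C(CC2=C(O)C(C)(C)C(O)=C(C(=O)CCC)C2=O)C(O)=C(C(=O)CCC)C1=O | intermediate
27 | 2-butanoyl-6-({3-butanoyl-5-[(3-butanoyl-2,4-dihydroxy-6-methoxyphenyl)methyl]-2,4,6-trihydroxyphenyl}methyl)-3,5-dihydroxy-4,4-dimethylcyclohexa-2,5-dien-1-one | CCCC(=O)C1=C(O)C(C)(C)C(O)=C(Cc2c(O)c(Cc3c(OC)cc(O)c(C(=O)CCC)c3O)c(O)c(C(=O)CCC)c2O)C1=O | target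

**Step count and risks**

Total steps: 11. Longest linear sequence: 9 steps (1, 2, 3, 5, 6, 7, 8, 9, 11).

Steps most likely to fail:

Step 5. The electrocyclic opening of 6 may be slow because one methyl group must rotate inward. The vinylketene may dimerise, the siloxyalkyne may decompose thermally before it is intercepted, or the cascade may stall at the alkenylcyclobutenone stage. The fallback uses known chemistry and sets out from 19. Double C-methylation of 19 with iodomethane and NaOMe in methanol (dearomatising gem-dimethylation of an acylphloroglucinol) would give 2-butanoyl-3,5-dihydroxy-4,4-dimethylcyclohexa-2,5-dien-1-one F1. Mannich reaction of F1 with 23 and i-Pr2NEt would give 2-butanoyl-6-[(dimethylamino)methyl]-3,5-dihydroxy-4,4-dimethylcyclohexa-2,5-dien-1-one F2. Heating F2 with excess 19 in dioxane would give 22, where the route is rejoined.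

Step 8. The ring of 19 may be alkylated twice, the silyl ether may cleave incompletely, or the new methylene bridge may redistribute under acid. The fallback sets out from 18 and brings ring B in with one position already blocked by its second bridge carbon. 19 would be monoaminomethylated with 23 in MeCN without base, so that the product is deactivated as its ammonium salt, to give 1-{3-[(dimethylamino)methyl]-2,4,6-trihydroxyphenyl}butan-1-one F3 (handled as the hydroiodide). This salt and 18 would be joined with TsOH·H2O in aqueous dioxane, where the protonated aminomethyl group cannot ionise, and neutralisation with NaHCO3 would give 24 directly, so that step 9 is no longer needed.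

Step 11. At the temperature needed for amine loss the methylene bridges may scramble by retro-Michael fragmentation, 25 may be alkylated twice, or alkylation may occur at oxygen. The fallback sets out from 22 and reverses the roles of the partners. 25 would be aminomethylated with 23 and i-Pr2NEt to 1-{3-[(dimethylamino)methyl]-2,6-dihydroxy-4-methoxyphenyl}butan-1-one F4. F4 would be added slowly to 22 in dioxane at 90 °C, so that the ring C quinone methide is trapped by the single free aromatic C–H of 22, giving 27.

**Further compounds**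

F1 | step 5 | 2-butanoyl-3,5-dihydroxy-4,4-dimethylcyclohexa-2,5-dien-1-one | CCCC(=O)C1=C(O)C(C)(C)C(O)=CC1=O
F2 | step 5 | 2-butanoyl-6-[(dimethylamino)methyl]-3,5-dihydroxy-4,4-dimethylcyclohexa-2,5-dien-1-one | CCCC(=O)C1=C(O)C(C)(C)C(O)=C(CN(C)C)C1=O
F3 | step 8 | 1-{3-[(dimethylamino)methyl]-2,4,6-trihydroxyphenyl}butan-1-one | CCCC(=O)c1c(O)cc(O)c(CN(C)C)c1O
F4 | step 11 | 1-{3-[(dimethylamino)methyl]-2,6-dihydroxy-4-methoxyphenyl}butan-1-one | CCCC(=O)c1c(O)cc(OC)c(CN(C)C)c1O
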